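The target and the isomer of the product are what I read at the end of this flask, but first comes the question of how much starting material the protic impurity takes away for good.

    starting material + starting material ⇌ target (K1 = 0.11 L mol⁻¹, k1 = 1.01 × 10⁻⁴ L mol⁻¹ s⁻¹)
    starting material ⇌ dormant form (K2 = 0.594, k2 = 3.04 × 10⁻⁴ s⁻¹)
    starting material + protic impurity → quenched substrate (k3 = 2.76 × 10⁻⁴ L mol⁻¹ s⁻¹)
    target ⇌ isomer of the product (K4 = 4.52, k4 = 0.00158 s⁻¹)

starting material 2.8 M; protic impurity 0.280 M; time 25 h

- which holds at 25 h: what has brought the reaction to rest, or that it has not come to rest (it is still moving / all of the starting material has reacted / forward and back rates have come level)
- how much target there is at 25 h, in percent of the starting material charged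
- how much isomer of the product there is at 25 h, in percent of the starting material charged

In this flask the protic impurity is the limiting reagent of the quench, with 0.280 M, less than the 2.8 M of starting material, and the quench has no way back. Its balance is simple: each impurity that reacts removes one starting material into quenched substrate. So the quench share is 10.0%: charged impurity over charged starting material, the part lost for good once the impurity has reacted away.

What does the remainder do? If the reversible steps stand at equilibrium, 2.52 M of starting material is shared among the free form, the dormant form, the target and the isomer, the last two counted double. The constants then give [starting material] = 0.927 M, so I reckon 6.75% of target and 30.5% of isomer.

Is there time for this? At that [starting material] the impurity lives 1.09 h, and material in the isomer returns through the target in about 1.67 h. Both are shorter than the run, so I expect level rates at the end.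

The forecast says forward and back rates have come level, with 6.75% of target and 30.5% of isomer, on the ground that “all the reversible steps have reached equilibrium”.

The simulated flask gives forward and back rates have come level, with 6.75% of target and 30.5% of isomer. In this flask half of the quench turnover is done by 0.366 h, far sooner than the end of the run. At 12.5 h the impurity stands at 0% of its charge and quenched substrate at 10.0%, the quench share. In the neighbour flask with 0.70 M of starting material, the same impurity charge gives a quench share of 40.0%, and that flask holds 39.9% of quenched substrate at 25.0 h.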